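Palisadin B is disconnected across C5a–C9a, the vicinal CH/C(CH3)–O pair of its cyclohexane ring. A SmI2 ketyl–olefin cyclisation of an acyclic keto enoate joins the methyl ketone carbon (future C9a, carrying O1 and the angular methyl) to the enoate β-carbon (future C5a) in one operation, closing the six-membered ring and setting both centres relative to the C7 silyloxy stereocentre. The precursor already holds the C6 gem-dimethyl carbon and C7–O, set by an asymmetric isobutyrate aldol. Its ester becomes C4/C5 of the oxepene, which is closed by methacrylate ring-closing metathesis. C2 and both bromides are introduced late.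

Key step: step 7

Remark: atom labels (O1, C2 … C9a) follow 1-benzoxepine numbering of the target throughout; hydroxy aldehyde 12 equilibrates with its trans-fused lactol and is drawn in the open form.

Step 1
Reactants: 1 pent-4-enal; 2 1-methoxy-2-methyl-1-(trimethylsilyloxy)prop-1-ene
Product: 4 methyl (3S)-3-hydroxy-2,2-dimethylhept-6-enoate, via silyl ether 3 (not isolated)
Conditions: N-tosyl-D-valine (1.1 equiv), BH3·THF (1.0 equiv), CH2Cl2, 0 °C to rt; then 1 and 2, −78 °C; aq. HCl/THF work-up
Reagents that add atoms: none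
Why: Kiyooka-type Mukaiyama aldol in which the aldehyde, activated on the D-valine-derived oxazaborolidinone (made with a slight excess of the acid so that no free borane can hydroborate the alkene), is attacked on one face by the tetrasubstituted silyl ketene acetal, which should set the carbinol centre (future C7) as S, the transient TMS ether 3 being hydrolysed on work-up.

Step 2
Reactants: 4 methyl (3S)-3-hydroxy-2,2-dimethylhept-6-enoate
Product: 5 methyl (3S)-3-(tert-butyldimethylsilyloxy)-2,2-dimethylhept-6-enoate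
Conditions: TBSOTf, 2,6-lutidine, CH2Cl2, 0 °C
Reagents that add atoms: tert-butyldimethylsilyl trifluoromethanesulfonate, CC(C)(C)[Si](C)(C)OS(=O)(=O)C(F)(F)F
Why: Silylation of a hindered secondary alcohol with a silyl triflate and a non-nucleophilic base is reliable and leaves the ester and the alkene untouched.

Step 3
Reactants: 5 methyl (3S)-3-(tert-butyldimethylsilyloxy)-2,2-dimethylhept-6-enoate
Product: 6 (3S)-3-(tert-butyldimethylsilyloxy)-2,2-dimethylhept-6-en-1-ol
Conditions: i-Bu2AlH (2.5 equiv), CH2Cl2, −78 to 0 °C; aq. potassium sodium tartrate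
Reagents that add atoms: none
Why: Full reduction of the ester with i-Bu2AlH gives the neopentyl primary alcohol without touching the silyl ether or the isolated alkene.

Step 4
Reactants: 6 (3S)-3-(tert-butyldimethylsilyloxy)-2,2-dimethylhept-6-en-1-ol
Product: 7 (3S)-3-(tert-butyldimethylsilyloxy)-2,2-dimethylhept-6-enal
Conditions: Dess–Martin periodinane, CH2Cl2, rt
Reagents that add atoms: none
Why: Dess–Martin oxidation stops at the aldehyde, which has no α-hydrogen and therefore can neither epimerise nor eliminate the β-silyloxy group.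

Step 5
Reactants: 7 (3S)-3-(tert-butyldimethylsilyloxy)-2,2-dimethylhept-6-enal; 8 trimethyl phosphonoacetate
Product: 9 methyl (2E,5S)-5-(tert-butyldimethylsilyloxy)-4,4-dimethylnona-2,8-dienoate
Conditions: NaH, THF, 0 to 40 °C
Reagents that add atoms: none
Why: Horner–Wadsworth–Emmons olefination of a non-enolisable aldehyde with the sodium phosphonoacetate anion should give the E-enoate.

Step 6
Reactants: 9 methyl (2E,5S)-5-(tert-butyldimethylsilyloxy)-4,4-dimethylnona-2,8-dienoate
Product: 10 methyl (2E,5S)-5-(tert-butyldimethylsilyloxy)-4,4-dimethyl-8-oxonon-2-enoate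
Conditions: PdCl2 (10 mol%), CuCl (1 equiv), O2 (1 atm), DMF/H2O (7:1), rt
Reagents that add atoms: water, O
Why: Tsuji–Wacker oxidation converts the unhindered terminal alkene into the methyl ketone with Markovnikov selectivity, while the electron-poor enoate alkene next to the quaternary carbon is inert to PdCl2.

Step 7
Reactants: 10 methyl (2E,5S)-5-(tert-butyldimethylsilyloxy)-4,4-dimethyl-8-oxonon-2-enoate
Product: 11 methyl 2-[(1S,3S,6S)-3-(tert-butyldimethylsilyloxy)-6-hydroxy-2,2,6-trimethylcyclohexyl]acetate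
Conditions: SmI2 (2.5 equiv), HMPA (10 equiv), t-BuOH (2.5 equiv), THF, −78 °C, slow addition of 10; aq. NH4Cl
Reagents that add atoms: none
Why: SmI2 transfers one electron to the methyl ketone to give a samarium ketyl, whose carbon adds to the enoate β-carbon; a second electron turns the α-ester radical into a samarium enolate that t-BuOH protonates. The closest known reaction type is the SmI2-mediated ketyl–olefin (ketone–enoate) reductive cyclisation used for 2-hydroxycycloalkylacetates. The cyclohexane closes in the 6-exo-trig mode, forming C5a–C9a as its only new bond. At C9a the bulky HMPA-solvated O–Sm group takes the equatorial site of the chair and stays away from the ester-bearing alkene, so the methyl group ends axial and the hydroxyl trans to the acetate arm; at C5a the E-enoate sits equatorial on the same chair, and the equatorial C7 silyloxy group decides which chair is used, so both new centres should be set as S relative to C7. The step needs chemoselectivity (ketyl formation and addition to the single electron-poor alkene, secured by the absence of C–Br bonds, free hydroxyls or other acceptors and by the gem-dimethyl tether that favours closure) and 1,3-diastereoselectivity relative to C7, secured by the equatorial OTBS group.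

Step 8
Reactants: 11 methyl 2-[(1S,3S,6S)-3-(tert-butyldimethylsilyloxy)-6-hydroxy-2,2,6-trimethylcyclohexyl]acetate
Product: 12 2-[(1S,3S,6S)-3-(tert-butyldimethylsilyloxy)-6-hydroxy-2,2,6-trimethylcyclohexyl]acetaldehyde
Conditions: i-Bu2AlH (2.2 equiv), CH2Cl2, −78 °C; aq. potassium sodium tartrate
Reagents that add atoms: none
Why: Partial reduction of the methyl ester at −78 °C should stop at the aluminium hemiacetal, stabilised by the neighbouring aluminium alkoxide, so that work-up releases the aldehyde as a hydroxy aldehyde/lactol mixture.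

Step 9
Reactants: 12 2-[(1S,3S,6S)-3-(tert-butyldimethylsilyloxy)-6-hydroxy-2,2,6-trimethylcyclohexyl]acetaldehyde
Product: 13 (1S,2S,4S)-4-(tert-butyldimethylsilyloxy)-1,3,3-trimethyl-2-(prop-2-en-1-yl)cyclohexan-1-ol
Conditions: Ph3PCH3Br (3 equiv), KOt-Bu (2.8 equiv), THF, 0 °C to rt
Reagents that add atoms: methyltriphenylphosphonium bromide, C[P+](c1ccccc1)(c1ccccc1)c1ccccc1.[Br-]
Why: Wittig methylenation with an excess of the non-stabilised ylide converts the aldehyde, drawn from the lactol equilibrium, into the terminal alkene and tolerates the free tertiary hydroxyl.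

Step 10
Reactants: 13 (1S,2S,4S)-4-(tert-butyldimethylsilyloxy)-1,3,3-trimethyl-2-(prop-2-en-1-yl)cyclohexan-1-ol; 14 methacryloyl chloride
Product: 16 (1S,2S,4S)-4-(tert-butyldimethylsilyloxy)-1,3,3-trimethyl-2-(prop-2-en-1-yl)cyclohexyl 2-methylprop-2-enoate, via lithium alkoxide 15 (not isolated)
Conditions: n-BuLi (1.05 equiv), THF, −78 °C; then 14, −78 to 0 °C
Reagents that add atoms: none
Why: O-Acylation of the preformed tertiary lithium alkoxide with the acid chloride overcomes the low nucleophilicity of the hindered alcohol.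

Step 11
Reactants: 16 (1S,2S,4S)-4-(tert-butyldimethylsilyloxy)-1,3,3-trimethyl-2-(prop-2-en-1-yl)cyclohexyl 2-methylprop-2-enoate
Product: 17 (5aS,7S,9aS)-7-(tert-butyldimethylsilyloxy)-3,6,6,9a-tetramethyl-5a,6,7,8,9,9a-hexahydro-1-benzoxepin-2(5H)-one
Conditions: second-generation Grubbs catalyst (10 mol%), toluene (2 mM), 80 °C
Reagents that add atoms: none
Why: Ring-closing metathesis between the allyl group and the methacrylate closes the seven-membered lactone with loss of ethene and can only give the endocyclic Z C3=C4 alkene.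

Step 12
Reactants: 17 (5aS,7S,9aS)-7-(tert-butyldimethylsilyloxy)-3,6,6,9a-tetramethyl-5a,6,7,8,9,9a-hexahydro-1-benzoxepin-2(5H)-one
Product: 18 (5aS,7S,9aS)-7-(tert-butyldimethylsilyloxy)-3,6,6,9a-tetramethyl-2-methylidene-2,5,5a,6,7,8,9,9a-octahydro-1-benzoxepine
Conditions: Cp2TiMe2 (3 equiv), toluene, 70 °C, dark; filtration through basic alumina
Reagents that add atoms: bis(cyclopentadienyl)dimethyltitanium (Cp2TiMe2), C[Ti](C)(C1C=CC=C1)C1C=CC=C1
Why: Petasis methylenation, in which Cp2Ti=CH2 formed thermally from Cp2TiMe2 adds [2+2] to the lactone carbonyl and cycloreverts to the exocyclic enol ether, supplies the carbon of the later bromomethyl group without acid or strong base.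

Step 13
Reactants: 18 (5aS,7S,9aS)-7-(tert-butyldimethylsilyloxy)-3,6,6,9a-tetramethyl-2-methylidene-2,5,5a,6,7,8,9,9a-octahydro-1-benzoxepine
Product: 20 [(2R,5aS,7S,9aS)-7-(tert-butyldimethylsilyloxy)-3,6,6,9a-tetramethyl-2,5,5a,6,7,8,9,9a-octahydro-1-benzoxepin-2-yl]methanol, via alkylborane 19 (not isolated)
Conditions: 9-BBN (2 equiv), THF, 0 °C to rt; then aq. NaOH, H2O2, 0 °C
Reagents that add atoms: hydrogen peroxide, OO
Why: Hydroboration–oxidation places boron on the terminal carbon of the enol ether and delivers hydrogen to C2 from the face opposite the axial C9a methyl group, which should set C2 as R (CH2OH cis to the angular methyl), while 9-BBN leaves the trisubstituted ring alkene alone.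

Step 14
Reactants: 20 [(2R,5aS,7S,9aS)-7-(tert-butyldimethylsilyloxy)-3,6,6,9a-tetramethyl-2,5,5a,6,7,8,9,9a-octahydro-1-benzoxepin-2-yl]methanol
Product: 21 (2R,5aS,7S,9aS)-2-(bromomethyl)-7-(tert-butyldimethylsilyloxy)-3,6,6,9a-tetramethyl-2,5,5a,6,7,8,9,9a-octahydro-1-benzoxepine
Conditions: CBr4, PPh3, CH2Cl2, 0 °C
Reagents that add atoms: tetrabromomethane, BrC(Br)(Br)Br
Why: Appel bromination of the unhindered primary alcohol proceeds by SN2 displacement of the alkoxyphosphonium ion under neutral conditions that spare the silyl ether and the allylic ether.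

Step 15
Reactants: 21 (2R,5aS,7S,9aS)-2-(bromomethyl)-7-(tert-butyldimethylsilyloxy)-3,6,6,9a-tetramethyl-2,5,5a,6,7,8,9,9a-octahydro-1-benzoxepine
Product: 22 (2R,5aS,7S,9aS)-2-(bromomethyl)-3,6,6,9a-tetramethyl-2,5,5a,6,7,8,9,9a-octahydro-1-benzoxepin-7-ol
Conditions: HF·pyridine, THF, rt to 40 °C
Reagents that add atoms: none
Why: Acidic fluoride removes the hindered silyl ether without the basic conditions that could eliminate HBr from the β-alkoxy primary bromide.

Step 16
Reactants: 22 (2R,5aS,7S,9aS)-2-(bromomethyl)-3,6,6,9a-tetramethyl-2,5,5a,6,7,8,9,9a-octahydro-1-benzoxepin-7-ol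
Product: 23 (2R,5aS,9aS)-2-(bromomethyl)-3,6,6,9a-tetramethyl-2,5,5a,8,9,9a-hexahydro-1-benzoxepin-7(6H)-one
Conditions: Dess–Martin periodinane, CH2Cl2, rt
Reagents that add atoms: none
Why: Dess–Martin oxidation of the secondary alcohol gives the ketone flanked by the quaternary C6, erasing the C7 centre before it is reset.

Step 17
Reactants: 23 (2R,5aS,9aS)-2-(bromomethyl)-3,6,6,9a-tetramethyl-2,5,5a,8,9,9a-hexahydro-1-benzoxepin-7(6H)-one
Product: 24 (2R,5aS,7R,9aS)-2-(bromomethyl)-3,6,6,9a-tetramethyl-2,5,5a,6,7,8,9,9a-octahydro-1-benzoxepin-7-ol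
Conditions: LiBH(s-Bu)3 (1.2 equiv), THF, −78 °C; then aq. NaOH, H2O2, 0 °C
Reagents that add atoms: none
Why: The bulky LiBH(s-Bu)3 attacks the cyclohexanone along the equatorial trajectory, away from the axial hydrogens at C5a and C9, which should give the axial (7R) alcohol, and at −78 °C it should not displace the primary bromide.

Step 18
Reactants: 24 (2R,5aS,7R,9aS)-2-(bromomethyl)-3,6,6,9a-tetramethyl-2,5,5a,6,7,8,9,9a-octahydro-1-benzoxepin-7-ol
Product: 25 palisadin B, (2R,5aS,7S,9aS)-7-bromo-2-(bromomethyl)-3,6,6,9a-tetramethyl-2,5,5a,6,7,8,9,9a-octahydro-1-benzoxepine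
Conditions: CBr4, PPh3, toluene, 50 °C
Reagents that add atoms: tetrabromomethane, BrC(Br)(Br)Br
Why: Appel bromination with inversion, in which bromide displaces the axial alkoxyphosphonium group from the equatorial side to give the equatorial (7S) bromide, is a known way to turn axial alcohols beside a gem-dimethyl carbon into equatorial bromides in terpenoid rings.

Compound list

1 | pent-4-enal | C=CCCC=O | starting material
2 | 1-methoxy-2-methyl-1-(trimethylsilyloxy)prop-1-ene | COC(O[Si](C)(C)C)=C(C)C | starting material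
3 | methyl (3S)-2,2-dimethyl-3-(trimethylsilyloxy)hept-6-enoate | COC(=O)C(C)(C)[C@@H](O[Si](C)(C)C)CCC=C | intermediate
4 | methyl (3S)-3-hydroxy-2,2-dimethylhept-6-enoate | COC(=O)C(C)(C)[C@@H](O)CCC=C | intermediate
5 | methyl (3S)-3-(tert-butyldimethylsilyloxy)-2,2-dimethylhept-6-enoate | COC(=O)C(C)(C)[C@@H](O[Si](C)(C)C(C)(C)C)CCC=C | intermediate
6 | (3S)-3-(tert-butyldimethylsilyloxy)-2,2-dimethylhept-6-en-1-ol | OCC(C)(C)[C@@H](O[Si](C)(C)C(C)(C)C)CCC=C | intermediate
7 | (3S)-3-(tert-butyldimethylsilyloxy)-2,2-dimethylhept-6-enal | O=CC(C)(C)[C@@H](O[Si](C)(C)C(C)(C)C)CCC=C | intermediate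
8 | trimethyl phosphonoacetate | COC(=O)CP(=O)(OC)OC | starting material
9 | methyl (2E,5S)-5-(tert-butyldimethylsilyloxy)-4,4-dimethylnona-2,8-dienoate | COC(=O)/C=C/C(C)(C)[C@@H](O[Si](C)(C)C(C)(C)C)CCC=C | intermediate
10 | methyl (2E,5S)-5-(tert-butyldimethylsilyloxy)-4,4-dimethyl-8-oxonon-2-enoate | CC(=O)CC[C@H](O[Si](C)(C)C(C)(C)C)C(C)(C)/C=C/C(=O)OC | intermediate
11 | methyl 2-[(1S,3S,6S)-3-(tert-butyldimethylsilyloxy)-6-hydroxy-2,2,6-trimethylcyclohexyl]acetate | COC(=O)C[C@H]1C(C)(C)[C@@H](O[Si](C)(C)C(C)(C)C)CC[C@]1(C)O | intermediate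
12 | 2-[(1S,3S,6S)-3-(tert-butyldimethylsilyloxy)-6-hydroxy-2,2,6-trimethylcyclohexyl]acetaldehyde | O=CC[C@H]1C(C)(C)[C@@H](O[Si](C)(C)C(C)(C)C)CC[C@]1(C)O | intermediate
13 | (1S,2S,4S)-4-(tert-butyldimethylsilyloxy)-1,3,3-trimethyl-2-(prop-2-en-1-yl)cyclohexan-1-ol | C=CC[C@H]1C(C)(C)[C@@H](O[Si](C)(C)C(C)(C)C)CC[C@]1(C)O | intermediate
14 | methacryloyl chloride | CC(=C)C(=O)Cl | starting material
15 | lithium (1S,2S,4S)-4-(tert-butyldimethylsilyloxy)-1,3,3-trimethyl-2-(prop-2-en-1-yl)cyclohexan-1-olate | C=CC[C@H]1C(C)(C)[C@@H](O[Si](C)(C)C(C)(C)C)CC[C@]1(C)[O-].[Li+] | intermediate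
16 | (1S,2S,4S)-4-(tert-butyldimethylsilyloxy)-1,3,3-trimethyl-2-(prop-2-en-1-yl)cyclohexyl 2-methylprop-2-enoate | C=CC[C@H]1C(C)(C)[C@@H](O[Si](C)(C)C(C)(C)C)CC[C@]1(C)OC(=O)C(C)=C | intermediate
17 | (5aS,7S,9aS)-7-(tert-butyldimethylsilyloxy)-3,6,6,9a-tetramethyl-5a,6,7,8,9,9a-hexahydro-1-benzoxepin-2(5H)-one | CC1=CC[C@H]2C(C)(C)[C@@H](O[Si](C)(C)C(C)(C)C)CC[C@]2(C)OC1=O | intermediate
18 | (5aS,7S,9aS)-7-(tert-butyldimethylsilyloxy)-3,6,6,9a-tetramethyl-2-methylidene-2,5,5a,6,7,8,9,9a-octahydro-1-benzoxepine | CC1=CC[C@H]2C(C)(C)[C@@H](O[Si](C)(C)C(C)(C)C)CC[C@]2(C)OC1=C | intermediate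
19 | 9-{[(2S,5aS,7S,9aS)-7-(tert-butyldimethylsilyloxy)-3,6,6,9a-tetramethyl-2,5,5a,6,7,8,9,9a-octahydro-1-benzoxepin-2-yl]methyl}-9-borabicyclo[3.3.1]nonane | CC1=CC[C@H]2C(C)(C)[C@@H](O[Si](C)(C)C(C)(C)C)CC[C@]2(C)O[C@H]1CB1C2CCCC1CCC2 | intermediate
20 | [(2R,5aS,7S,9aS)-7-(tert-butyldimethylsilyloxy)-3,6,6,9a-tetramethyl-2,5,5a,6,7,8,9,9a-octahydro-1-benzoxepin-2-yl]methanol | CC1=CC[C@H]2C(C)(C)[C@@H](O[Si](C)(C)C(C)(C)C)CC[C@]2(C)O[C@H]1CO | intermediate
21 | (2R,5aS,7S,9aS)-2-(bromomethyl)-7-(tert-butyldimethylsilyloxy)-3,6,6,9a-tetramethyl-2,5,5a,6,7,8,9,9a-octahydro-1-benzoxepine | CC1=CC[C@H]2C(C)(C)[C@@H](O[Si](C)(C)C(C)(C)C)CC[C@]2(C)O[C@H]1CBr | intermediate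
22 | (2R,5aS,7S,9aS)-2-(bromomethyl)-3,6,6,9a-tetramethyl-2,5,5a,6,7,8,9,9a-octahydro-1-benzoxepin-7-ol | CC1=CC[C@H]2C(C)(C)[C@@H](O)CC[C@]2(C)O[C@H]1CBr | intermediate
23 | (2R,5aS,9aS)-2-(bromomethyl)-3,6,6,9a-tetramethyl-2,5,5a,8,9,9a-hexahydro-1-benzoxepin-7(6H)-one | CC1=CC[C@H]2C(C)(C)C(=O)CC[C@]2(C)O[C@H]1CBr | intermediate
24 | (2R,5aS,7R,9aS)-2-(bromomethyl)-3,6,6,9a-tetramethyl-2,5,5a,6,7,8,9,9a-octahydro-1-benzoxepin-7-ol | CC1=CC[C@H]2C(C)(C)[C@H](O)CC[C@]2(C)O[C@H]1CBr | intermediate
25 | palisadin B, (2R,5aS,7S,9aS)-7-bromo-2-(bromomethyl)-3,6,6,9a-tetramethyl-2,5,5a,6,7,8,9,9a-octahydro-1-benzoxepine | CC1=CC[C@H]2C(C)(C)[C@@H](Br)CC[C@]2(C)O[C@H]1CBr | target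

Total step count: 18. Longest linear sequence: 18 steps (from pent-4-enal 1).

Steps most likely to fail

Step 7. The two chair transition states may be poorly discriminated, because the equatorial preference of a silyloxy group beside a quaternary carbon is small. Simple ketone reduction or pinacol coupling may also outrun addition to the congested β-carbon. Fallback (sets out from 9, returns at 12): the C5a–C9a bond is made by a polar, metal-templated allylation instead of a radical closure. Reduction of 9 with i-Bu2AlH gives (2E,5S)-5-(tert-butyldimethylsilyloxy)-4,4-dimethylnona-2,8-dien-1-ol F1. Tsuji–Wacker oxidation (PdCl2, CuCl, O2) of its terminal alkene gives (5S,7E)-5-(tert-butyldimethylsilyloxy)-9-hydroxy-6,6-dimethylnon-7-en-2-one F2. CBr4/PPh3 converts this into (5S,7E)-9-bromo-5-(tert-butyldimethylsilyloxy)-6,6-dimethylnon-7-en-2-one F3. CrCl2 in THF then forms the allylchromium species, whose γ-carbon should add to the ketone through a closed chair to give (1S,2S,4S)-4-(tert-butyldimethylsilyloxy)-2-ethenyl-1,3,3-trimethylcyclohexan-1-ol F4. Hydroboration–oxidation of the vinyl group (9-BBN, then NaOH/H2O2) gives 2-[(1S,3S,6S)-3-(tert-butyldimethylsilyloxy)-6-hydroxy-2,2,6-trimethylcyclohexyl]ethan-1-ol F5, and TEMPO/PhI(OAc)2 oxidation of the primary hydroxyl delivers 12.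

Step 18. The activated axial oxygen may be lost by E2 elimination toward C8 or by methyl migration from C6 instead of being displaced, and PPh3 may slowly be alkylated by the primary bromide under the forcing conditions. Fallback (sets out from 24, returns at 25): activation and displacement are separated and the phosphine is removed from the system. Chloromethanesulfonyl chloride and pyridine convert 24 into (2R,5aS,7R,9aS)-2-(bromomethyl)-3,6,6,9a-tetramethyl-2,5,5a,6,7,8,9,9a-octahydro-1-benzoxepin-7-yl chloromethanesulfonate F7, a sulfonate suited to SN2 displacement at hindered secondary carbons. LiBr in DMF then displaces it with inversion to give 25.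

Step 13. The dienol ether may hydrolyse before it is hydroborated, facial control at C2 may be incomplete, or the ring alkene may compete for the borane. Fallback (sets out from 17, returns at 21): carbon and bromine are brought in together and hydride is delivered last. LiCH2Br, generated from CH2Br2 and n-BuLi at −90 °C in the presence of 17, adds to the lactone carbonyl to give (5aS,7S,9aS)-2-(bromomethyl)-7-(tert-butyldimethylsilyloxy)-3,6,6,9a-tetramethyl-2,5,5a,6,7,8,9,9a-octahydro-1-benzoxepin-2-ol F6 as an anomer mixture. Et3SiH with BF3·OEt2 at −40 °C reduces the derived allylic oxocarbenium ion, with hydride again expected to enter C2 anti to the C9a methyl group, giving 21 directly and bypassing steps 12 to 14.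

Further compounds

F1 | step 7 | (2E,5S)-5-(tert-butyldimethylsilyloxy)-4,4-dimethylnona-2,8-dien-1-ol | OC/C=C/C(C)(C)[C@@H](O[Si](C)(C)C(C)(C)C)CCC=C
F2 | step 7 | (5S,7E)-5-(tert-butyldimethylsilyloxy)-9-hydroxy-6,6-dimethylnon-7-en-2-one | CC(=O)CC[C@H](O[Si](C)(C)C(C)(C)C)C(C)(C)/C=C/CO
F3 | step 7 | (5S,7E)-9-bromo-5-(tert-butyldimethylsilyloxy)-6,6-dimethylnon-7-en-2-one | CC(=O)CC[C@H](O[Si](C)(C)C(C)(C)C)C(C)(C)/C=C/CBr
F4 | step 7 | (1S,2S,4S)-4-(tert-butyldimethylsilyloxy)-2-ethenyl-1,3,3-trimethylcyclohexan-1-ol | C=C[C@H]1C(C)(C)[C@@H](O[Si](C)(C)C(C)(C)C)CC[C@]1(C)O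
F5 | step 7 | 2-[(1S,3S,6S)-3-(tert-butyldimethylsilyloxy)-6-hydroxy-2,2,6-trimethylcyclohexyl]ethan-1-ol | OCC[C@H]1C(C)(C)[C@@H](O[Si](C)(C)C(C)(C)C)CC[C@]1(C)O
F6 | step 13 | (5aS,7S,9aS)-2-(bromomethyl)-7-(tert-butyldimethylsilyloxy)-3,6,6,9a-tetramethyl-2,5,5a,6,7,8,9,9a-octahydro-1-benzoxepin-2-ol | CC1=CC[C@H]2C(C)(C)[C@@H](O[Si](C)(C)C(C)(C)C)CC[C@]2(C)OC1(O)CBr
F7 | step 18 | (2R,5aS,7R,9aS)-2-(bromomethyl)-3,6,6,9a-tetramethyl-2,5,5a,6,7,8,9,9a-octahydro-1-benzoxepin-7-yl chloromethanesulfonate | CC1=CC[C@H]2C(C)(C)[C@H](OS(=O)(=O)CCl)CC[C@]2(C)O[C@H]1CBr
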